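**Retrosynthetic overview**
1. Polymatin A ⇐ intramolecular Cr(II) Barbier allylation/lactonisation forming C6–C7: the ten-membered carbocycle closes first, and the trans-γ-lactone forms immediately afterwards in the same step.
2. Acyclic enal–allyl bromide ⇐ late Ni/Cr (NHK) coupling at C9–C10 of West vinyl iodide 7 (C1–C6, C10, C14, C15) with East aldehyde 16 (C7–C9, C11–C13, angelate).
3. West 7 ⇐ Grignard addition, Johnson–Claisen (4E alkene), iodo-Wittig (Z-iodoenoate, which becomes the cis C1=C10 bond).
4. East 16 ⇐ (S)-glycidol (source of C8) → epoxy aldehyde → Wittig → Pd-catalysed epoxide opening by angelic acid → oxidation.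

Assumption: atoms are labelled with germacrane numbering (lactone C12–O–C6, CO2Me = C14 on C10, angelate on O-8, OH on C9). The given SMILES is read as 6R,7S,8S,9S, C4=C5 E, C1=C10 ring-cis (CIP E), angelate Z.

**West fragment**

Step 1
Reactants: 1 (2,2-dimethoxyacetaldehyde, anhydrous), 2 (isopropenylmagnesium bromide)
Product: 3 (1,1-dimethoxy-3-methylbut-3-en-2-ol, racemic)
Conditions: THF, −78 → 0 °C; aq. NH4Cl
Reagents that add atoms: none (both reactants are numbered)
Why: Grignard 1,2-addition gives the 2-substituted allylic alcohol needed for the Claisen step; its stereocentre is destroyed in step 2.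

Step 2
Reactants: 3, 4 (trimethyl orthoacetate)
Product: 5 (methyl (E)-6,6-dimethoxy-4-methylhex-4-enoate)
Conditions: 4 (excess), cat. EtCO2H, 110–130 °C, MeOH distilled off
Reagents that add atoms: none (4 is numbered)
Why: Johnson–Claisen rearrangement through a chair transition state with the CH(OMe)2 group equatorial gives the E-trisubstituted C4=C5 alkene and adds C1–C3.

Step 3
Reactants: 5
Product: 6 ((E)-6,6-dimethoxy-4-methylhex-4-enal)
Conditions: DIBAL-H (1.05 equiv), CH2Cl2, −78 °C; Rochelle salt
Reagents that add atoms: none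
Why: Partial DIBAL reduction of the methyl ester stops at the aldehyde at −78 °C; the acetal and alkene are inert.

Step 4
Reactants: 6
Product: 7 (methyl (2Z,6E)-2-iodo-8,8-dimethoxy-6-methylocta-2,6-dienoate)
Conditions: Ph3P=CHCO2Me, NIS, CH2Cl2, −20 °C; then K2CO3, 6, rt
Reagents that add atoms: methyl (triphenylphosphoranylidene)acetate, COC(=O)C=P(c1ccccc1)(c1ccccc1)c1ccccc1; N-iodosuccinimide, O=C1CCC(=O)N1I
Why: Wittig olefination with the in-situ iodo-ylide Ph3P=C(I)CO2Me puts the ester trans to the chain, giving the (Z)-α-iodoenoate whose geometry becomes the cis C1=C10 bond.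

**East fragment**

Step 5
Reactants: 8 (methyl 2-bromo-3-hydroxypropanoate)
Product: 9 (methyl 2-bromo-3-[(tert-butyldimethylsilyl)oxy]propanoate)
Conditions: TBSCl, imidazole, CH2Cl2, 0 °C
Reagents that add atoms: TBSCl, CC(C)(C)[Si](C)(C)Cl
Why: Silylation of the primary alcohol protects the future C13 oxygen.

Step 6
Reactants: 9
Product: 10 (methyl 3-[(tert-butyldimethylsilyl)oxy]-2-(triphenylphosphoranylidene)propanoate)
Conditions: PPh3, MeCN, 70 °C; then aq. Na2CO3/CH2Cl2, 0 °C
Reagents that add atoms: triphenylphosphine, c1ccc(cc1)P(c1ccccc1)c1ccccc1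
Why: SN2 quaternisation of PPh3 by the α-bromo ester and deprotonation give an ester-stabilised, α-substituted Wittig ylide.

Step 7
Reactants: 11 ((S)-glycidol)
Product: 12 ((R)-oxirane-2-carbaldehyde; same spatial arrangement, descriptor changes by CIP priority only)
Conditions: Dess–Martin periodinane, NaHCO3, CH2Cl2, 0 °C; filtered solution used directly
Reagents that add atoms: none
Why: Dess–Martin oxidation of the primary alcohol under buffered conditions leaves the epoxide stereocentre (future C8) untouched.

Step 8
Reactants: 12, 10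
Product: 13 (methyl (2E)-2-{[(tert-butyldimethylsilyl)oxy]methyl}-3-[(2S)-oxiran-2-yl]prop-2-enoate)
Conditions: CH2Cl2, 0 °C → rt
Reagents that add atoms: none (10 is numbered)
Why: Wittig reaction of the stabilised ylide gives the trisubstituted enoate with the ester trans to C8 (CH2OTBS cis to C8) under neutral conditions that do not epimerise the epoxy aldehyde.

Step 9
Reactants: 13, 14 (angelic acid, (Z)-2-methylbut-2-enoic acid)
Product: 15 (methyl (2E,4S)-5-hydroxy-4-{[(2Z)-2-methylbut-2-enoyl]oxy}-2-{[(tert-butyldimethylsilyl)oxy]methyl}pent-2-enoate)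
Conditions: Pd(PPh3)4 (5 mol%), 14 (1.5 equiv), THF, 0 °C → rt
Reagents that add atoms: none (14 is numbered)
Why: Tsuji–Trost opening of the vinyl epoxide: Pd(0) ionises with inversion and the angelate attacks the only non-quaternary allyl terminus (C8) anti to Pd, so net retention sets C8 as S and frees the C9 primary alcohol in one operation.

Step 10
Reactants: 15
Product: 16 (methyl (2E,4S)-4-{[(2Z)-2-methylbut-2-enoyl]oxy}-5-oxo-2-{[(tert-butyldimethylsilyl)oxy]methyl}pent-2-enoate)
Conditions: Dess–Martin periodinane, NaHCO3, CH2Cl2, 0 °C; used crude at once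
Reagents that add atoms: none
Why: Non-basic Dess–Martin oxidation gives the α-acyloxy aldehyde without epimerising the acidic C8–H or isomerising the angelate.

**Coupling and endgame**

Step 11
Reactants: 7, 16
Product: 17 (methyl (2E,4S,5S,6E,10E)-2-{[(tert-butyldimethylsilyl)oxy]methyl}-5-hydroxy-12,12-dimethoxy-6-(methoxycarbonyl)-10-methyl-4-{[(2Z)-2-methylbut-2-enoyl]oxy}dodeca-2,6,10-trienoate)
Conditions: CrCl2, NiCl2 (cat.), Kishi-type chiral oxazoline–sulfonamide ligand (enantiomer that directs Si-face addition), Et3N, THF/MeCN, 4 Å MS, rt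
Reagents that add atoms: none
Why: Nozaki–Hiyama–Kishi coupling: Ni inserts into the C–I bond with retention and the vinyl-Cr(III) adds only to the aldehyde, preserving the cis C1=C10 geometry; because the substrate's Felkin bias favours the 8,9-anti (9R) adduct, the chiral Cr complex is used to direct attack to the Si face and set C9 as S.

Step 12
Reactants: 17
Product: 18 (methyl (2E,4S,5S,6E,10E)-5-hydroxy-2-(hydroxymethyl)-6-(methoxycarbonyl)-10-methyl-4-{[(2Z)-2-methylbut-2-enoyl]oxy}-12-oxododeca-2,6,10-trienoate)
Conditions: aq. HF (48%), MeCN/H2O, 0 °C → rt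
Reagents that add atoms: water, O
Why: Acid removes the primary TBS ether and hydrolyses the α,β-unsaturated dimethyl acetal to the E-enal in one operation, under conditions too mild to move the angelate or ionise the C9 alcohol.

Step 13
Reactants: 18
Product: 19 (methyl (2Z,4S,5S,6E,10E)-2-(bromomethyl)-5-hydroxy-6-(methoxycarbonyl)-10-methyl-4-{[(2Z)-2-methylbut-2-enoyl]oxy}-12-oxododeca-2,6,10-trienoate)
Conditions: CBr4 (1.2 equiv), PPh3 (1.1 equiv), 2,6-lutidine, CH2Cl2, −30 → 0 °C
Reagents that add atoms: carbon tetrabromide, BrC(Br)(Br)Br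
Why: Appel bromination is selective for the primary allylic C13–OH over the hindered secondary C9–OH and leaves the enal intact.

Step 14
Reactants: 19
Product: 20 (polymatin A; (6R,7S,8S,9S)-8-angeloyloxy-9-hydroxy-14-methoxycarbonyl melampolide 12,6-lactone)
Conditions: CrCl2 (8 equiv), THF, 2 mM, syringe-pump addition, rt; aq. NH4Cl work-up
Reagents that add atoms: none
Why: Intramolecular Nozaki–Hiyama/Barbier allylation: the 2-(methoxycarbonyl)allyl-Cr(III) adds through C7 to the C6 enal in a chair transition state with C5 and C8 pseudo-equatorial (6,7-anti, hence trans-lactone), the C8/C9 centres and the cis C1=C10 bond are expected to fix the ring conformation so that C6 is R and C7 is S, and the Cr alkoxide lactonises onto the adjacent methyl ester.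

**Compound list**
1 | 2,2-dimethoxyacetaldehyde | COC(OC)C=O | starting material
2 | isopropenylmagnesium bromide | CC(=C)[Mg]Br | starting material
3 | 1,1-dimethoxy-3-methylbut-3-en-2-ol (racemic) | COC(OC)C(O)C(C)=C | intermediate
4 | trimethyl orthoacetate | CC(OC)(OC)OC | starting material
5 | methyl (E)-6,6-dimethoxy-4-methylhex-4-enoate | COC(=O)CC/C(C)=C/C(OC)OC | intermediate
6 | (E)-6,6-dimethoxy-4-methylhex-4-enal | O=CCC/C(C)=C/C(OC)OC | intermediate
7 | methyl (2Z,6E)-2-iodo-8,8-dimethoxy-6-methylocta-2,6-dienoate | COC(=O)/C(I)=C/CC/C(C)=C/C(OC)OC | intermediate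
8 | methyl 2-bromo-3-hydroxypropanoate (racemic) | COC(=O)C(Br)CO | starting material
9 | methyl 2-bromo-3-[(tert-butyldimethylsilyl)oxy]propanoate | COC(=O)C(Br)CO[Si](C)(C)C(C)(C)C | intermediate
10 | methyl 3-[(tert-butyldimethylsilyl)oxy]-2-(triphenylphosphoranylidene)propanoate | COC(=O)C(CO[Si](C)(C)C(C)(C)C)=P(c1ccccc1)(c1ccccc1)c1ccccc1 | intermediate
11 | (S)-glycidol | OC[C@H]1CO1 | starting material
12 | (R)-oxirane-2-carbaldehyde | O=C[C@H]1CO1 | intermediate
13 | methyl (2E)-2-{[(tert-butyldimethylsilyl)oxy]methyl}-3-[(2S)-oxiran-2-yl]prop-2-enoate | COC(=O)/C(CO[Si](C)(C)C(C)(C)C)=C/[C@H]1CO1 | intermediate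
14 | angelic acid | C/C=C(/C)C(=O)O | starting material
15 | methyl (2E,4S)-5-hydroxy-4-(angeloyloxy)-2-{[(tert-butyldimethylsilyl)oxy]methyl}pent-2-enoate | COC(=O)/C(CO[Si](C)(C)C(C)(C)C)=C/[C@H](OC(=O)/C(C)=C\C)CO | intermediate
16 | methyl (2E,4S)-4-(angeloyloxy)-5-oxo-2-{[(tert-butyldimethylsilyl)oxy]methyl}pent-2-enoate | COC(=O)/C(CO[Si](C)(C)C(C)(C)C)=C/[C@H](OC(=O)/C(C)=C\C)C=O | intermediate
17 | NHK adduct (C9–OH, C6 acetal, C13–OTBS) | COC(OC)/C=C(\C)CC/C=C(/C(=O)OC)[C@H](O)[C@@H](OC(=O)/C(C)=C\C)/C=C(\CO[Si](C)(C)C(C)(C)C)C(=O)OC | intermediate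
18 | enal diol (C6 aldehyde, C9–OH, C13–OH) | O=C/C=C(\C)CC/C=C(/C(=O)OC)[C@H](O)[C@@H](OC(=O)/C(C)=C\C)/C=C(\CO)C(=O)OC | intermediate
19 | enal allylic bromide | O=C/C=C(\C)CC/C=C(/C(=O)OC)[C@H](O)[C@@H](OC(=O)/C(C)=C\C)/C=C(\CBr)C(=O)OC | intermediate
20 | polymatin A | C=C1C(=O)O[C@@H]2/C=C(\C)CC/C=C(/C(=O)OC)[C@H](O)[C@@H](OC(=O)/C(C)=C\C)[C@@H]12 | target

**Totals**
Total steps: 14. Longest linear sequence: 9 (steps 5, 6, 8, 9, 10, 11, 12, 13, 14).

**Three steps most likely to fail**
1. Step 11 (NHK coupling). The ligand must override the Felkin preference for the 9R epimer, aldehyde 16 can epimerise at C8, and the angelate may migrate to the new C9 alkoxide. Fallback: accept the Felkin-favoured adduct, oxidise C9–OH to the enone and set C9 by a Felkin-controlled 1,2-reduction (NaBH4/CeCl3, −78 °C), which gives the 8,9-syn (9S) alcohol.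
2. Step 14 (macrocyclic Barbier). Risks are 1,4-elimination of the C8 angelate from the allyl-chromium, formation of the 6,7-cis or 7-epi lactone, and oligomerisation. Fallback: swap the two C–C bond formations. Join the halves at C6–C7 by allylboration of the free enal with a configurationally defined (E)-2-(methoxycarbonyl)allylboronate made from the East half (stereospecific trans-lactone), then close the ring by intramolecular Ni/Cr coupling at C9–C10.
3. Step 9 (Pd-catalysed epoxide opening). Risks are loss of stereochemical fidelity through π-allyl isomerisation, angelate-to-tiglate isomerisation by phosphine, and acyl migration to the primary alcohol. Fallback: take C8 from (R)-2,3-O-isopropylideneglyceraldehyde instead. Wittig with 10, acetonide removal, primary TES protection, Yamaguchi angeloylation of the secondary alcohol, then Swern oxidation of the TES ether directly to aldehyde 16, with no π-allyl chemistry.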